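**Strategy.** Ring A is grown from a five-membered ring and not closed directly. C10, C4 and C3 come from the cyclopentane of camphoric anhydride, which carries the C10 methyl, the C4 gem-dimethyl group and, after Baeyer–Villiger oxidation, the C3 oxygen. A Carroll rearrangement attaches an allylsilane chain made from (S)-citronellic acid, giving the precursor: a cyclopentyl carbinol (C5) with a tethered allylsilane. In the key step, ionisation at C5 makes quaternary C4 migrate from C10 to C5: the cyclopentane expands to ring A, and the new C10 cation is trapped by the allylsilane, closing ring B (C9–C10) with the C8=C17 methylene. The step exploits the C10–C4–C5 triad of ring A: a migrating quaternary carbon beside a cation-stabilising ring-fusion carbon.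

Key step: step 9

Remark: labdane numbering is used for all intermediates (ring A = C1–C5 and C10; ring B = C5–C10; C17 = exocyclic methylene carbon; C11–C16 = side chain), and the target is read as (13S)-3β,7α-diacetoxylabd-8(17)-en-15-oic acid of the normal series (3S,5R,7R,9R,10S,13S).

Step 1
Reactants: 1 (1R,5S)-1,8,8-trimethyl-3-oxabicyclo[3.2.1]octane-2,4-dione (anhydride of (1R,3S)-camphoric acid)
Product: 2 (1R,3S)-3-acetyl-1,2,2-trimethylcyclopentane-1-carboxylic acid
Conditions: MeMgBr (1.05 equiv), THF, −78 → 0 °C; then 1 M HCl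
Reagents that add atoms: methylmagnesium bromide C[Mg]Br
Why: Grignard opening of a cyclic anhydride should occur at the less hindered carbonyl (on the CH carbon, not on the methyl-bearing quaternary carbon), and at low temperature the keto carboxylate should resist a second addition; both stereocentres are untouched.

Step 2
Reactants: 2 (1R,3S)-3-acetyl-1,2,2-trimethylcyclopentane-1-carboxylic acid
Product: 3 (1R,3S)-3-acetoxy-1,2,2-trimethylcyclopentane-1-carboxylic acid
Conditions: mCPBA, CF3CO2H (cat.), CH2Cl2, rt
Reagents that add atoms: mCPBA OOC(=O)c1cccc(Cl)c1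
Why: Baeyer–Villiger oxidation, in which the secondary ring carbon should migrate in preference to methyl and with retention, so the C3 oxygen of the target is installed directly as its acetate with the (S) configuration inherited from camphoric acid.

Step 3
Reactants: 3 (1R,3S)-3-acetoxy-1,2,2-trimethylcyclopentane-1-carboxylic acid
Product: 5 5-{[(1R,3S)-3-acetoxy-1,2,2-trimethylcyclopentyl](hydroxy)methylidene}-2,2-dimethyl-1,3-dioxane-4,6-dione (acyl Meldrum's acid), via acid chloride 4 (not isolated)
Conditions: (COCl)2, DMF (cat.), CH2Cl2, 0 °C → rt; then Meldrum's acid, pyridine, DMAP (cat.), CH2Cl2, 0 °C → rt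
Reagents that add atoms: Meldrum's acid CC1(C)OC(=O)CC(=O)O1; oxalyl chloride ClC(=O)C(=O)Cl (chlorine of 4 only)
Why: acid chloride formation and C-acylation of Meldrum's acid are standard and give a storable acylketene precursor that supplies C5 (carbonyl) and C6 (CH2); the acetate should survive these conditions.

Step 4
Reactants: 6 (S)-citronellic acid
Product: 7 2-(trimethylsilyl)ethyl (3S)-3,7-dimethyloct-6-enoate
Conditions: 2-(trimethylsilyl)ethanol, DCC, DMAP (cat.), CH2Cl2, 0 °C → rt
Reagents that add atoms: 2-(trimethylsilyl)ethanol OCC[Si](C)(C)C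
Why: Steglich esterification masks C15 as a fluoride-labile ester that should survive every later step and can be removed at the end without touching the two acetates; the C13 stereocentre comes from the chiral pool.

Step 5
Reactants: 7 2-(trimethylsilyl)ethyl (3S)-3,7-dimethyloct-6-enoate
Product: 8 2-(trimethylsilyl)ethyl (3S)-3-methyl-6-oxohexanoate
Conditions: O3, CH2Cl2/MeOH, −78 °C; then Me2S, −78 °C → rt
Reagents that add atoms: ozone [O-][O+]=O
Why: ozonolysis with reductive work-up cleaves the only alkene and unveils C9 as an aldehyde, with the remote C13 centre unaffected.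

Step 6
Reactants: 8 2-(trimethylsilyl)ethyl (3S)-3-methyl-6-oxohexanoate; 9 (2-bromoallyl)trimethylsilane
Product: 11 2-(trimethylsilyl)ethyl (3S)-6-hydroxy-3-methyl-7-[(trimethylsilyl)methyl]oct-7-enoate (both C6 epimers), via Grignard reagent 10 (not isolated)
Conditions: 9, Mg, THF, rt; then 8, THF, −78 °C; H2O work-up
Reagents that add atoms: magnesium [Mg] (in 10 only)
Why: Grignard addition of the 2-metallated allylsilane, which should take the aldehyde much faster than the ester at −78 °C; the new carbinol centre needs no control because it becomes sp2 (C9) in step 7.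

Step 7
Reactants: 5 acyl Meldrum's acid; 11 2-(trimethylsilyl)ethyl (3S)-6-hydroxy-3-methyl-7-[(trimethylsilyl)methyl]oct-7-enoate
Product: 13 2-(trimethylsilyl)ethyl (3S,6Z)-10-[(1R,3S)-3-acetoxy-1,2,2-trimethylcyclopentyl]-3-methyl-10-oxo-7-[(trimethylsilyl)methyl]dec-6-enoate, via β-keto ester 12 (not isolated)
Conditions: 1,2-dichlorobenzene, 110 °C (alcoholysis), then 180 °C (rearrangement, −CO2)
Reagents that add atoms: none
Why: thermolysis of 5 gives an acylketene that alcohol 11 should trap as β-keto ester 12, and further heating should trigger the Carroll rearrangement ([3,3] shift of the ester enol, then decarboxylation) that forms C6–C7; a chair transition state with the side chain equatorial should place C11 trans to C7, the alkene geometry needed in step 9.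

Step 8
Reactants: 13 the C5 ketone (dec-6-enoate numbering: 10-oxo)
Product: 14 2-(trimethylsilyl)ethyl (3S,6Z,10S)-10-[(1R,3S)-3-acetoxy-1,2,2-trimethylcyclopentyl]-10-hydroxy-3-methyl-7-[(trimethylsilyl)methyl]dec-6-enoate
Conditions: (R)-Me-CBS oxazaborolidine (0.3 equiv), catecholborane, toluene, −78 → −40 °C
Reagents that add atoms: none
Why: Corey–Bakshi–Shibata reduction, in which the catalyst should distinguish the quaternary cyclopentyl group (large) from the CH2 chain (small) and give the (S)-carbinol at C5 by reagent control; catecholborane should not hydroborate the allylsilane or reduce the esters at this temperature.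

Step 9
Reactants: 14 the (10S)-alcohol (C5 carbinol)
Product: 16 2-(trimethylsilyl)ethyl (13S)-3β-acetoxylabd-8(17)-en-15-oate, via triflate 15 (not isolated)
Conditions: Tf2O, 2,6-di-tert-butyl-4-methylpyridine, CH2Cl2, −78 → −20 °C
Reagents that add atoms: triflic anhydride O=S(=O)(OS(=O)(=O)C(F)(F)F)C(F)(F)F (triflate group of 15 only)
Why: Proposed new method: the triflate 15 of the neopentylic C5 carbinol should ionise below −20 °C with anti-periplanar 1,2-shift of the quaternary C4 from C10 to C5 (Wagner–Meerwein, cyclopentylcarbinyl to cyclohexyl), so that the cyclopentane becomes six-membered ring A and a tertiary cation appears at C10, which the tethered allylsilane attacks through C9 before the silyl group is lost to leave the C8=C17 methylene. The closest known reaction types are the solvolytic Wagner–Meerwein (Demjanov-type) ring expansion of 1-alkylcyclopentylcarbinyl sulfonates and the allylsilane-terminated cation–olefin cyclisation of monocyclic cyclohexyl cations; their union in one cascade is the untested part. Ring A is not closed but enlarged (five to six atoms by the C4 shift), and ring B closes by 6-endo-trig attack of the C8=C9 alkene on the C10 cation through a chair transition state. C5 is fixed by inversion at the (S)-carbinol carbon (C4 enters anti to the departing triflate), C10 by closure of the cation with the C6 tether equatorial and the new C9–C10 bond anti to C4–C5 (trans-decalin, the sense found in stepwise cyclisations of cyclogeranyl-type cations; the camphor-derived C10 configuration is erased in the planar cation), and C9 by the alkene geometry, which puts C11 equatorial. The step needs C4 to migrate rather than C1 or the C10 methyl, which its full substitution (best able to carry positive charge) and the relief of cyclopentane strain should secure, and it needs ring closure to outrun proton loss, which the tether and the hindered base (no free triflic acid, no protodesilylation) should secure.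

Step 10
Reactants: 16 2-(trimethylsilyl)ethyl (13S)-3β-acetoxylabd-8(17)-en-15-oate
Product: 17 2-(trimethylsilyl)ethyl (13S)-3β-acetoxy-7α-hydroxylabd-8(17)-en-15-oate
Conditions: SeO2 (0.5 equiv), t-BuOOH (anhydrous, 3 equiv), CH2Cl2, 0 °C → rt
Reagents that add atoms: selenium dioxide O=[Se]=O (delivers the oxygen, catalytic); tert-butyl hydroperoxide CC(C)(C)OO (terminal oxidant)
Why: SeO2 allylic oxidation (ene reaction at C17 with removal of the axial H-7α, then [2,3]-sigmatropic shift) should deliver oxygen axially to the α-face of C7, the ring CH2 being oxidised in preference to the tertiary C9–H.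

Step 11
Reactants: 17 2-(trimethylsilyl)ethyl (13S)-3β-acetoxy-7α-hydroxylabd-8(17)-en-15-oate
Product: 18 2-(trimethylsilyl)ethyl (13S)-3β,7α-diacetoxylabd-8(17)-en-15-oate
Conditions: Ac2O, pyridine, DMAP (cat.), CH2Cl2, rt
Reagents that add atoms: acetic anhydride CC(=O)OC(C)=O
Why: DMAP-catalysed acylation should acetylate the hindered axial allylic alcohol without ionising it or moving the alkene.

Step 12
Reactants: 18 2-(trimethylsilyl)ethyl (13S)-3β,7α-diacetoxylabd-8(17)-en-15-oate
Product: 19 (13S)-3β,7α-diacetoxylabd-8(17)-en-15-oic acid (CNP0169875.1)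
Conditions: TBAF, THF, 0 °C → rt; then dilute aq. HCl to pH 3
Reagents that add atoms: none
Why: fluoride-induced β-elimination of the 2-(trimethylsilyl)ethyl ester should free the C15 acid under non-hydrolytic conditions that leave both acetates and the allylic system intact.

**Compound list**

1 | (1R,5S)-1,8,8-trimethyl-3-oxabicyclo[3.2.1]octane-2,4-dione ((1R,3S)-camphoric anhydride) | CC1(C)[C@@H]2CC[C@@]1(C)C(=O)OC2=O | starting material
2 | (1R,3S)-3-acetyl-1,2,2-trimethylcyclopentane-1-carboxylic acid | C[C@@]1(C(=O)O)CC[C@H](C(C)=O)C1(C)C | intermediate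
3 | (1R,3S)-3-acetoxy-1,2,2-trimethylcyclopentane-1-carboxylic acid | C[C@@]1(C(=O)O)CC[C@H](OC(C)=O)C1(C)C | intermediate
4 | (1R,3S)-3-acetoxy-1,2,2-trimethylcyclopentane-1-carbonyl chloride (not isolated) | C[C@@]1(C(=O)Cl)CC[C@H](OC(C)=O)C1(C)C | intermediate
5 | 5-{[(1R,3S)-3-acetoxy-1,2,2-trimethylcyclopentyl](hydroxy)methylidene}-2,2-dimethyl-1,3-dioxane-4,6-dione | C[C@@]1(C(O)=C2C(=O)OC(C)(C)OC2=O)CC[C@H](OC(C)=O)C1(C)C | intermediate
6 | (S)-citronellic acid, (3S)-3,7-dimethyloct-6-enoic acid | CC(C)=CCC[C@H](C)CC(=O)O | starting material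
7 | 2-(trimethylsilyl)ethyl (3S)-3,7-dimethyloct-6-enoate | CC(C)=CCC[C@H](C)CC(=O)OCC[Si](C)(C)C | intermediate
8 | 2-(trimethylsilyl)ethyl (3S)-3-methyl-6-oxohexanoate | O=CCC[C@H](C)CC(=O)OCC[Si](C)(C)C | intermediate
9 | (2-bromoallyl)trimethylsilane | C=C(Br)C[Si](C)(C)C | starting material
10 | [3-(trimethylsilyl)prop-1-en-2-yl]magnesium bromide (not isolated) | C=C([Mg]Br)C[Si](C)(C)C | intermediate
11 | 2-(trimethylsilyl)ethyl (3S)-6-hydroxy-3-methyl-7-[(trimethylsilyl)methyl]oct-7-enoate (both C6 epimers) | C=C(C[Si](C)(C)C)C(O)CC[C@H](C)CC(=O)OCC[Si](C)(C)C | intermediate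
12 | 3-[(1R,3S)-3-acetoxy-1,2,2-trimethylcyclopentyl]-3-oxopropanoate ester of alcohol 11 (not isolated) | C[C@@]1(C(=O)CC(=O)OC(CC[C@H](C)CC(=O)OCC[Si](C)(C)C)C(=C)C[Si](C)(C)C)CC[C@H](OC(C)=O)C1(C)C | intermediate
13 | 2-(trimethylsilyl)ethyl (3S,6Z)-10-[(1R,3S)-3-acetoxy-1,2,2-trimethylcyclopentyl]-3-methyl-10-oxo-7-[(trimethylsilyl)methyl]dec-6-enoate | C[C@@]1(C(=O)CC/C(C[Si](C)(C)C)=C/CC[C@H](C)CC(=O)OCC[Si](C)(C)C)CC[C@H](OC(C)=O)C1(C)C | intermediate
14 | 2-(trimethylsilyl)ethyl (3S,6Z,10S)-10-[(1R,3S)-3-acetoxy-1,2,2-trimethylcyclopentyl]-10-hydroxy-3-methyl-7-[(trimethylsilyl)methyl]dec-6-enoate | C[C@@]1([C@@H](O)CC/C(C[Si](C)(C)C)=C/CC[C@H](C)CC(=O)OCC[Si](C)(C)C)CC[C@H](OC(C)=O)C1(C)C | intermediate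
15 | (10S)-trifluoromethanesulfonate of 14 (not isolated) | C[C@@]1([C@@H](OS(=O)(=O)C(F)(F)F)CC/C(C[Si](C)(C)C)=C/CC[C@H](C)CC(=O)OCC[Si](C)(C)C)CC[C@H](OC(C)=O)C1(C)C | intermediate
16 | 2-(trimethylsilyl)ethyl (13S)-3β-acetoxylabd-8(17)-en-15-oate (trans-decalin, 5α-H, 9α-H, 10β-methyl) | C=C1CC[C@H]2C(C)(C)[C@@H](OC(C)=O)CC[C@]2(C)[C@H]1CC[C@H](C)CC(=O)OCC[Si](C)(C)C | intermediate
17 | 2-(trimethylsilyl)ethyl (13S)-3β-acetoxy-7α-hydroxylabd-8(17)-en-15-oate | C=C1[C@H](O)C[C@H]2C(C)(C)[C@@H](OC(C)=O)CC[C@]2(C)[C@H]1CC[C@H](C)CC(=O)OCC[Si](C)(C)C | intermediate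
18 | 2-(trimethylsilyl)ethyl (13S)-3β,7α-diacetoxylabd-8(17)-en-15-oate | C=C1[C@H](OC(C)=O)C[C@H]2C(C)(C)[C@@H](OC(C)=O)CC[C@]2(C)[C@H]1CC[C@H](C)CC(=O)OCC[Si](C)(C)C | intermediate
19 | (13S)-3β,7α-diacetoxylabd-8(17)-en-15-oic acid (CNP0169875.1) | C=C1[C@H](OC(C)=O)C[C@H]2C(C)(C)[C@@H](OC(C)=O)CC[C@]2(C)[C@H]1CC[C@H](C)CC(=O)O | target

**Step count and risks**

Total step count: 12. Longest linear sequence: 9 steps (steps 1–3 and 7–12; the chain branch, steps 4–6 and 7–12, is equally long).

Steps most likely to fail:

Step 9 (the labelled step). What may go wrong: migration of C1 or of the C10 methyl group instead of C4, proton loss from the C10 cation before ring B closes, or closure on the other face of the cation to a cis-fused decalin. The fallback uses known chemistry and separates ring expansion from ring closure. It sets out from 14: MsCl/Et3N should give the methanesulfonate F1. Buffered solvolysis (CaCO3, acetone/H2O, 50 °C) is the classical Wagner–Meerwein ring expansion of a cyclopentylcarbinyl sulfonate with capture of the tertiary cation by water; it should give the monocyclic tertiary alcohol F2, in which ring A is already six-membered and C10 carries OH (both C10 epimers). F2 is then ionised with SnCl4 in CH2Cl2 at −78 °C, a standard tertiary-alcohol-initiated, allylsilane-terminated cation–olefin cyclisation, which returns to the route at 16.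

Step 8. What may go wrong: slow hydride delivery to the hindered ketone, poor facial selectivity through mismatch with the ring stereocentres, or hydroboration of the allylsilane. The fallback sets out from 13: substrate-controlled reduction with NaBH4/CeCl3·7H2O (MeOH, −40 °C) should give 14 together with its (10R)-epimer F3. The two are diastereomers and are separated by chromatography; F3 is oxidised back to 13 with Dess–Martin periodinane and recycled, so the route is rejoined at 14.

Step 10. What may go wrong: over-oxidation to the enone, oxygen delivery to the wrong face of C7, or attack at C9. The fallback sets out from 16: the oxidation is driven through to the 7-ketone F4 (SeO2/t-BuOOH, then Dess–Martin periodinane on the crude allylic alcohols). Luche reduction (NaBH4, CeCl3·7H2O, MeOH, −78 °C) should deliver hydride axially from the α-face and give the equatorial 7β-alcohol F5. Mitsunobu inversion with acetic acid (PPh3, DIAD, THF) should then install the 7α-acetate directly, rejoining the route at 18.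

Further compounds
F1 | step 9 | (10S)-methanesulfonate of 14 | C[C@@]1([C@@H](OS(C)(=O)=O)CC/C(C[Si](C)(C)C)=C/CC[C@H](C)CC(=O)OCC[Si](C)(C)C)CC[C@H](OC(C)=O)C1(C)C
F2 | step 9 | 2-(trimethylsilyl)ethyl (3S,6Z)-9-[(1S,3S)-3-acetoxy-6-hydroxy-2,2,6-trimethylcyclohexyl]-3-methyl-7-[(trimethylsilyl)methyl]non-6-enoate (ring-expanded tertiary C10 alcohol, both C10 epimers) | CC1(O)CC[C@H](OC(C)=O)C(C)(C)[C@@H]1CC/C(C[Si](C)(C)C)=C/CC[C@H](C)CC(=O)OCC[Si](C)(C)C
F3 | step 8 | (10R)-epimer of alcohol 14 | C[C@@]1([C@H](O)CC/C(C[Si](C)(C)C)=C/CC[C@H](C)CC(=O)OCC[Si](C)(C)C)CC[C@H](OC(C)=O)C1(C)C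
F4 | step 10 | 2-(trimethylsilyl)ethyl (13S)-3β-acetoxy-7-oxolabd-8(17)-en-15-oate | C=C1C(=O)C[C@H]2C(C)(C)[C@@H](OC(C)=O)CC[C@]2(C)[C@H]1CC[C@H](C)CC(=O)OCC[Si](C)(C)C
F5 | step 10 | 2-(trimethylsilyl)ethyl (13S)-3β-acetoxy-7β-hydroxylabd-8(17)-en-15-oate | C=C1[C@@H](O)C[C@H]2C(C)(C)[C@@H](OC(C)=O)CC[C@]2(C)[C@H]1CC[C@H](C)CC(=O)OCC[Si](C)(C)C
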